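**Strategy.** Ring B, the resorcinol ring C1'–C6' that hangs from C3 of ring C and carries hydroxyls at C2' and C4', is cut out of the target and grown last on a finished ring A/ring C chromene. A photochemical Wolff rearrangement of an (E)-dienyl diazomethyl ketone gives a vinylketene. Its [2+2] addition to a silyl ynol ether, 4π opening and 6π closure form C5'–C6', C2'–C3', C4'–C5' and C1'–C2' in one operation, with C2'–O from the ketene carbonyl (free OH) and C4'–O from the ynol ether (silylated). The precursor is (E)-1-diazo-4-(5,7-dimethoxy-6-prenyl-2H-chromen-3-yl)but-3-en-2-one, built from a prenylated salicylaldehyde, acrolein and an acetonyl ylide.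

Key step: step 8

Assumption: crude material carried straight into a second operation of the same step is treated as not isolated; 3-phenylisoxazole 14 and ylide 10 are taken as catalogue chemicals.

Step 1
Reactants: 1 3,5-dimethoxyphenol
Product: 2 triisopropyl(3,5-dimethoxyphenoxy)silane
Conditions: i-Pr3SiCl, imidazole, DMF, rt
Reagents that add atoms: chlorotri(propan-2-yl)silane, CC(C)[Si](Cl)(C(C)C)C(C)C
Why: Standard O-silylation of a phenol, which masks the acidic OH with a bulky group that is a poor director for the metalation that follows.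

Step 2
Reactants: 2 triisopropyl(3,5-dimethoxyphenoxy)silane; 3 prenyl bromide (1-bromo-3-methylbut-2-ene)
Product: 6 3,5-dimethoxy-4-(3-methylbut-2-en-1-yl)phenol, via aryllithium 4 (not isolated), via prenylated silyl ether 5 (not isolated)
Conditions: n-BuLi, THF, 0 °C to rt; CuBr·SMe2 (10 mol %), 3 (1.0 equiv), −78 °C to rt; aq NH4Cl, concentrate; crude in THF, Bu4NF, 0 °C
Reagents that add atoms: prenyl bromide 3, CC(C)=CCBr; n-butyllithium, [Li]CCCC (lithium of 4 only)
Why: Directed ortho-metalation should remove the ring proton flanked by the two methoxy groups (the hindered silyloxy group does not direct to its own ortho positions), copper-catalysed SN2 allylation of aryllithium 4 at the primary carbon of 3 gives 5, and fluoride cleaves the aryl silyl ether once the volatile excess bromide is gone.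

Step 3
Reactants: 6 3,5-dimethoxy-4-(3-methylbut-2-en-1-yl)phenol
Product: 7 6-hydroxy-2,4-dimethoxy-3-(3-methylbut-2-en-1-yl)benzaldehyde
Conditions: MgCl2, Et3N, (CH2O)n, MeCN, reflux
Reagents that add atoms: paraformaldehyde (as formaldehyde), C=O
Why: Magnesium phenoxide-mediated ortho-formylation (Casnati–Skattebøl conditions) delivers formaldehyde only next to the phenol oxygen, the two ortho positions are equivalent, the para position is blocked, and the non-acidic medium spares the prenyl group.

Step 4
Reactants: 7 6-hydroxy-2,4-dimethoxy-3-(3-methylbut-2-en-1-yl)benzaldehyde; 8 acrolein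
Product: 9 5,7-dimethoxy-6-(3-methylbut-2-en-1-yl)-2H-chromene-3-carbaldehyde
Conditions: K2CO3, 1,4-dioxane, reflux
Reagents that add atoms: acrolein 8, C=CC=O
Why: Domino oxa-Michael addition of the phenoxide to acrolein and intramolecular aldol condensation onto the aryl aldehyde, the standard entry to 2H-chromene-3-carbaldehydes, closes ring C with C3 carrying the formyl group.

Step 5
Reactants: 9 5,7-dimethoxy-6-(3-methylbut-2-en-1-yl)-2H-chromene-3-carbaldehyde; 10 1-(triphenylphosphoranylidene)propan-2-one
Product: 11 (3E)-4-[5,7-dimethoxy-6-(3-methylbut-2-en-1-yl)-2H-chromen-3-yl]but-3-en-2-one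
Conditions: toluene, 90 °C
Reagents that add atoms: ylide 10, CC(=O)C=P(c1ccccc1)(c1ccccc1)c1ccccc1
Why: Wittig olefination with a ketone-stabilised ylide is E-selective and neutral, so the E geometry needed later is set here and the chromene and prenyl alkenes are untouched.

Step 6
Reactants: 11 (3E)-4-[5,7-dimethoxy-6-(3-methylbut-2-en-1-yl)-2H-chromen-3-yl]but-3-en-2-one
Product: 13 (3E)-1-diazo-4-[5,7-dimethoxy-6-(3-methylbut-2-en-1-yl)-2H-chromen-3-yl]but-3-en-2-one, via trifluoroacetyl diketone 12 (not isolated)
Conditions: LiN(SiMe3)2, THF, −78 °C; CF3CO2CH2CF3, −78 °C; dil. HCl work-up; crude in MeCN, MsN3, Et3N, rt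
Reagents that add atoms: methanesulfonyl azide, CS(=O)(=O)N=[N+]=[N-] (N2 unit of 13); 2,2,2-trifluoroethyl trifluoroacetate, O=C(OCC(F)(F)F)C(F)(F)F (CF3CO unit of 12 only)
Why: Detrifluoroacetylative diazo transfer, in which kinetic deprotonation of the methyl group (C2-H2 of ring C is only cross-conjugated and far less acidic) and Claisen trifluoroacetylation give 12, which takes up the diazo group from the sulfonyl azide with loss of the trifluoroacetyl group, a sequence established for α,β-unsaturated methyl ketones.

Step 7
Reactants: 14 3-phenylisoxazole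
Product: 16 (triisopropylsilyloxy)acetylene, via lithium ethynolate 15 (not isolated)
Conditions: n-BuLi (1.0 equiv), THF, −78 to −50 °C; i-Pr3SiOTf, −78 to 0 °C
Reagents that add atoms: triisopropylsilyl trifluoromethanesulfonate, CC(C)[Si](OS(=O)(=O)C(F)(F)F)(C(C)C)C(C)C; n-butyllithium, [Li]CCCC (lithium of 15 only)
Why: Deprotonation at C5 of the isoxazole triggers the known cycloreversion to benzonitrile and lithium ethynolate 15, and the hard, bulky silyl triflate should silylate this ambident anion at oxygen as it does substituted ynolates.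

Step 8
Reactants: 13 (3E)-1-diazo-4-[5,7-dimethoxy-6-(3-methylbut-2-en-1-yl)-2H-chromen-3-yl]but-3-en-2-one; 16 (triisopropylsilyloxy)acetylene
Product: 21 dehydroglyasperin D 4'-O-triisopropylsilyl ether, via vinylketene 17 (not isolated), via cyclobutenone 18 (not isolated), via dienylketene 19 (not isolated), via cyclohexadienone 20 (not isolated)
Conditions: 16 (3 equiv), hν (420–450 nm LEDs), degassed ClCH2CH2Cl, 20 °C; evaporate excess 16; toluene, 80 °C, dark
Reagents that add atoms: (triisopropylsilyloxy)acetylene 16, C#CO[Si](C(C)C)(C(C)C)C(C)C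
Why: Excitation of the diazo chromophore should expel N2 with 1,2-shift of the dienyl group (Wolff rearrangement, C5'–C6') to give vinylketene 17, which the electron-rich ynol ether captures at 20 °C in a [2+2] cycloaddition (nucleophilic CH terminus onto the ketene carbonyl carbon, C2'–C3' and C4'–C5') to give 4-alkenylcyclobutenone 18. On warming in the dark, strain-driven conrotatory 4π opening gives dienylketene 19, and ring B closes by disrotatory 6π electrocyclisation (C1'–C2') to cyclohexadienone 20, which tautomerises to phenol 21. This is the Danheiser benzannulation in its photochemical Wolff variant, known for alkenyl and aryl diazomethyl ketones with alkyl and silyl ynol ethers. No stereocentre survives, because the sp3 centres of 18 and 20 are racemic and are erased by ring opening and aromatisation. The step needs two selectivities: the regiochemistry of the [2+2], fixed by the polarity of the partners so that the ketene oxygen ends as free 2'-OH and the ynol oxygen as the 4'-silyl ether, and capture of 17 by 16 before any 6π closure onto C4 of ring C, secured by the E alkene from step 5 (retained in the migrating group), the excess of 16, and long-wavelength light that the diazo dienone absorbs but the chromene and isoflavene chromophores do not. Removing excess 16 before heating keeps the new 2'-OH away from ketene-type acylating agents.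

Step 9
Reactants: 21 dehydroglyasperin D 4'-O-triisopropylsilyl ether
Product: 22 dehydroglyasperin D
Conditions: Bu4NF, AcOH, THF, 0 °C, argon
Reagents that add atoms: none
Why: Fluoride cleavage of an aryl silyl ether, buffered with acetic acid so that the air- and base-sensitive resorcinol and the isoflav-3-ene never meet free phenoxide.

**Compound list**

1 | 3,5-dimethoxyphenol | COc1cc(O)cc(OC)c1 | starting material
2 | triisopropyl(3,5-dimethoxyphenoxy)silane | COc1cc(OC)cc(O[Si](C(C)C)(C(C)C)C(C)C)c1 | intermediate
3 | prenyl bromide (1-bromo-3-methylbut-2-ene) | CC(C)=CCBr | starting material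
4 | [2,6-dimethoxy-4-(triisopropylsilyloxy)phenyl]lithium | [Li]c1c(OC)cc(O[Si](C(C)C)(C(C)C)C(C)C)cc1OC | intermediate
5 | triisopropyl[3,5-dimethoxy-4-(3-methylbut-2-en-1-yl)phenoxy]silane | COc1cc(O[Si](C(C)C)(C(C)C)C(C)C)cc(OC)c1CC=C(C)C | intermediate
6 | 3,5-dimethoxy-4-(3-methylbut-2-en-1-yl)phenol | COc1cc(O)cc(OC)c1CC=C(C)C | intermediate
7 | 6-hydroxy-2,4-dimethoxy-3-(3-methylbut-2-en-1-yl)benzaldehyde | COc1cc(O)c(C=O)c(OC)c1CC=C(C)C | intermediate
8 | acrolein | C=CC=O | starting material
9 | 5,7-dimethoxy-6-(3-methylbut-2-en-1-yl)-2H-chromene-3-carbaldehyde | COc1cc2c(c(OC)c1CC=C(C)C)C=C(C=O)CO2 | intermediate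
10 | 1-(triphenylphosphoranylidene)propan-2-one | CC(=O)C=P(c1ccccc1)(c1ccccc1)c1ccccc1 | starting material
11 | (3E)-4-[5,7-dimethoxy-6-(3-methylbut-2-en-1-yl)-2H-chromen-3-yl]but-3-en-2-one | COc1cc2c(c(OC)c1CC=C(C)C)C=C(/C=C/C(C)=O)CO2 | intermediate
12 | (5E)-1,1,1-trifluoro-6-[5,7-dimethoxy-6-(3-methylbut-2-en-1-yl)-2H-chromen-3-yl]hex-5-ene-2,4-dione | COc1cc2c(c(OC)c1CC=C(C)C)C=C(/C=C/C(=O)CC(=O)C(F)(F)F)CO2 | intermediate
13 | (3E)-1-diazo-4-[5,7-dimethoxy-6-(3-methylbut-2-en-1-yl)-2H-chromen-3-yl]but-3-en-2-one | COc1cc2c(c(OC)c1CC=C(C)C)C=C(/C=C/C(=O)C=[N+]=[N-])CO2 | intermediate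
14 | 3-phenylisoxazole | c1ccc(-c2ccon2)cc1 | starting material
15 | lithium ethynolate | [Li+].[O-]C#C | intermediate
16 | (triisopropylsilyloxy)acetylene | C#CO[Si](C(C)C)(C(C)C)C(C)C | intermediate
17 | (3E)-4-[5,7-dimethoxy-6-(3-methylbut-2-en-1-yl)-2H-chromen-3-yl]buta-1,3-dien-1-one | COc1cc2c(c(OC)c1CC=C(C)C)C=C(/C=C/C=C=O)CO2 | intermediate
18 | 4-[(E)-2-[5,7-dimethoxy-6-(3-methylbut-2-en-1-yl)-2H-chromen-3-yl]ethenyl]-3-(triisopropylsilyloxy)cyclobut-2-en-1-one (racemic) | COc1cc2c(c(OC)c1CC=C(C)C)C=C(/C=C/C1C(=O)C=C1O[Si](C(C)C)(C(C)C)C(C)C)CO2 | intermediate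
19 | (3E,5E)-6-[5,7-dimethoxy-6-(3-methylbut-2-en-1-yl)-2H-chromen-3-yl]-3-(triisopropylsilyloxy)hexa-1,3,5-trien-1-one | COc1cc2c(c(OC)c1CC=C(C)C)C=C(/C=C/C=C(\C=C=O)O[Si](C(C)C)(C(C)C)C(C)C)CO2 | intermediate
20 | 6-[5,7-dimethoxy-6-(3-methylbut-2-en-1-yl)-2H-chromen-3-yl]-3-(triisopropylsilyloxy)cyclohexa-2,4-dien-1-one (racemic) | COc1cc2c(c(OC)c1CC=C(C)C)C=C(C1C=CC(O[Si](C(C)C)(C(C)C)C(C)C)=CC1=O)CO2 | intermediate
21 | dehydroglyasperin D 4'-O-triisopropylsilyl ether | COc1cc2c(c(OC)c1CC=C(C)C)C=C(c1ccc(O[Si](C(C)C)(C(C)C)C(C)C)cc1O)CO2 | intermediate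
22 | dehydroglyasperin D | COc1cc2c(c(OC)c1CC=C(C)C)C=C(c1ccc(O)cc1O)CO2 | target

**Step count.** Total: 9 steps (8 on the main line, 1 for the alkyne). Longest linear sequence: 8 steps (steps 1 to 6, 8, 9).

**Steps most likely to fail**

Step 8. Light may be spent on E to Z isomerisation of the dienone or on opening of the 2H-pyran instead of nitrogen loss. A Z-configured ketene would then close onto C4 of ring C before it meets the alkyne, and acylation of the new phenol by ketene would drain material further. The fallback generates the same vinylketene without light. It sets out from aldehyde 9 and returns at vinylketene 17, and from there through 18 to 20 at 21. Wittig olefination of 9 with the ylide from (2-carboxyethyl)triphenylphosphonium bromide (NaN(SiMe3)2, THF) should give (3E)-4-[5,7-dimethoxy-6-(3-methylbut-2-en-1-yl)-2H-chromen-3-yl]but-3-enoic acid F1. Carboxylate-bearing ylides are expected to favour the E alkene with conjugated aldehydes, and any Z isomer would be removed at the acid stage. Oxalyl chloride with catalytic DMF converts F1 into (3E)-4-[5,7-dimethoxy-6-(3-methylbut-2-en-1-yl)-2H-chromen-3-yl]but-3-enoyl chloride F2. Slow addition of F2 to Et3N and 16 in CH2Cl2 at rt gives 17 by 1,2-dehydrochlorination, the [2+2] capture follows in the dark, and warming to 80 °C completes the cascade.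

Step 7. The ambident ynolate may be silylated at carbon, leading to a silylketene. It may also lose its remaining proton to unfragmented lithioisoxazole, or the terminal silyl ynol ether may isomerise or hydrolyse during isolation. The fallback avoids ynolate silylation by making the C–O bond of the ynol ether before the triple bond and using a fluoride-labile alkyl group. It sets out from diazoketone 13 and returns at target 22. 2-(Trimethylsilyl)ethanol, KH and trichloroethylene in THF (−50 °C to rt) give (E)-1,2-dichlorovinyl 2-(trimethylsilyl)ethyl ether F3. Treatment with n-BuLi (2.2 equiv, −78 °C) and a methanol quench gives 2-(trimethylsilyl)ethyl ethynyl ether F4. F4 takes the place of 16 in step 8 and, through the same pericyclic cascade, should give dehydroglyasperin D 4'-O-[2-(trimethylsilyl)ethyl] ether F5. Bu4NF or CsF in DMF under argon then removes the silylethyl group by β-elimination to give 22.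

Step 2. Metalation may occur in part next to the silyloxy group, followed by migration of silicon from oxygen to carbon, and the allylation may be eroded by allylic transposition or halogen–lithium exchange. The fallback fixes the regiochemistry by introducing the oxygen last. It sets out from prenyl bromide 3, with commercial 1,3-dimethoxybenzene in place of 1 and 2, and returns at phenol 6. Lithiation of 1,3-dimethoxybenzene between the methoxy groups (n-BuLi, THF) and copper-catalysed allylation with 3 give 1,3-dimethoxy-2-(3-methylbut-2-en-1-yl)benzene F6. Sterically controlled iridium-catalysed C–H borylation ([Ir(OMe)(cod)]2, 4,4'-di-tert-butyl-2,2'-bipyridine, B2pin2, THF, 60 °C) at the only ring position without an ortho substituent gives 2-[3,5-dimethoxy-4-(3-methylbut-2-en-1-yl)phenyl]-4,4,5,5-tetramethyl-1,3,2-dioxaborolane F7. Oxidation with H2O2 and NaOH gives 6.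

**Further compounds**

F1 | step 8 | (3E)-4-[5,7-dimethoxy-6-(3-methylbut-2-en-1-yl)-2H-chromen-3-yl]but-3-enoic acid | COc1cc2c(c(OC)c1CC=C(C)C)C=C(/C=C/CC(=O)O)CO2
F2 | step 8 | (3E)-4-[5,7-dimethoxy-6-(3-methylbut-2-en-1-yl)-2H-chromen-3-yl]but-3-enoyl chloride | COc1cc2c(c(OC)c1CC=C(C)C)C=C(/C=C/CC(=O)Cl)CO2
F3 | step 7 | (E)-1,2-dichlorovinyl 2-(trimethylsilyl)ethyl ether | Cl/C=C(/Cl)OCC[Si](C)(C)C
F4 | step 7 | 2-(trimethylsilyl)ethyl ethynyl ether | C#COCC[Si](C)(C)C
F5 | step 7 | dehydroglyasperin D 4'-O-[2-(trimethylsilyl)ethyl] ether | COc1cc2c(c(OC)c1CC=C(C)C)C=C(c1ccc(OCC[Si](C)(C)C)cc1O)CO2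
F6 | step 2 | 1,3-dimethoxy-2-(3-methylbut-2-en-1-yl)benzene | COc1cccc(OC)c1CC=C(C)C
F7 | step 2 | 2-[3,5-dimethoxy-4-(3-methylbut-2-en-1-yl)phenyl]-4,4,5,5-tetramethyl-1,3,2-dioxaborolane | COc1cc(B2OC(C)(C)C(C)(C)O2)cc(OC)c1CC=C(C)C
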